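Why does the eta run go so slowly late on? Between 50.0 min and 80.0 min its product rose from 26% to 30% of the substrate charged, in readings that scatter by 2 percentage points, while 67% of the substrate stood unconverted.

| flask | substrate | free catalyst | added ligand | remark |
|---|---|---|---|---|
| eta | 0.13 M | 0.40 mM | 2 mM | run made earlier |
| gamma | 0.30 M | 0.40 mM | 2 mM | run made earlier |
| alpha | 0.20 M | 0.60 mM | 2 mM | run made earlier |
| flask | 0.20 M | 0.40 mM | 2.0 mM |  |

| run | time / min | product / % | substrate / % |
|---|---|---|---|
| eta | 20.0 | 9 | 91 |
| eta | 40.0 | 22 | 80 |
| eta | 50.0 | 26 | 76 |
| eta | 80.0 | 30 | 67 |
| gamma | 10.0 | 6 | 99 |
| gamma | 25.0 | 10 | 90 |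
| gamma | 50.0 | 18 | 80 |
| gamma | 80.0 | 22 | 73 |
| alpha | 6.00 | 7 | 95 |
| alpha | 12.0 | 11 | 96 |
| alpha | 30.0 | 17 | 80 |
| alpha | 80.0 | 44 | 57 |

(standard deviation of a reading: 2 percentage points)

- reactions considered so far: catalyst intermediate -> free catalyst + product; substrate + free catalyst -> catalyst intermediate; free catalyst + added ligand <-> idle complex

* factor on the rate of making product when 30% of the substrate are converted if free catalyst is charged twice over
* factor on the rate when 30% of the substrate are converted if free catalyst is charged at 0.080 mM instead

What happens in these flasks? Substrate and free catalyst give catalyst intermediate, which releases product and free catalyst. Outside that round, free catalyst and added ligand reversibly form idle complex.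

Which balance do you write first? That of the catalyst, the smaller charge: as fractions of its charge, free catalyst, catalyst intermediate and idle complex add up to one, and product comes from the intermediate fraction.

Can the added ligand run short in this flask? Catalyst charge over ligand charge gives 20.0%. This is the ligand ceiling, the fraction of its own charge that added ligand would lose if the whole catalyst charge went idle. At 0.080 mM the ceiling is 4.00%.

What follows from so small a ceiling? Because added ligand keeps at least 80.0% of its charge in this flask, forward capture per free catalyst stays at that share of its starting value or above. So forward capture is nearly pseudo-first-order and goes by the clock, whereas with substrate and added ligand charges held, the time to a given conversion depends on the catalyst charge.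

And your answer? With substrate and added ligand charges held, I expect a smaller catalyst charge to reach 30% conversion later, after more time for capture, so I reckon a factor above 2 on doubling and below 0.200 at 0.080 mM. That reckoning gives a direction, not a size.

The forecast said 4, range 2.5 to 7, and 0.03, range 0 to 0.12, on the ground: “That implies a strongly superlinear dependence”.

The flask gives 2.33 on doubling, below the forecast's range, and 0.114 at 0.080 mM, inside it; both lie on the side I reckoned.

    catalyst intermediate → free catalyst + product (k = 310 h⁻¹)
    substrate + free catalyst → catalyst intermediate (k = 1400 L mol⁻¹ h⁻¹)
    free catalyst + added ligand ⇌ idle complex (K = 1200 L mol⁻¹, k = 240 L mol⁻¹ h⁻¹)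

In this flask at 0.642 h, the half-life of free catalyst by the step with substrate is 0.18 min, far shorter than the 1.5 h by the forward step with added ligand. Even so, at 1.50 h idle complex holds 29.0% of the catalyst charge in this flask, which through the ceiling costs added ligand 5.80% of its charge, and at 0.080 mM, with ceiling 4.00%, catalyst intermediate at 30% conversion is 16.3% of the catalyst against 28.7% in this flask.

The data are calculated with constants of no real substance, noise included.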